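If electrophile is consumed by nucleophile, its fractional loss per minute, a pseudo-first-order rate, follows the free nucleophile, so the beta run works as a gauge.

| setting | beta | Friday's | Wednesday's |
|---|---|---|---|
| electrophile | 0.54 M | 0.80 M | 0.80 M |
| nucleophile | 0.96 M | 0.960 M | 0.960 M |
| free base | 1.6 M | 1.60 M | 2.10 M |
| remark | run made earlier |  |  |
| time |  | 25 min | 25 min |

beta run (percent of the electrophile charged)

| time / min | electrophile / % | target / % |
|---|---|---|
| 1.33 | 52.0 | 36.8 |
| 2.50 | 37.2 | 38.1 |
| 4.00 | 26.4 | 34.6 |
| 5.00 | 25.0 | 29.3 |

(standard deviation of a reading: 1 percentage point)

- no earlier run changes the charge of free base; that part of a forecast is a guess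

- part of the electrophile that has reacted at the end, Friday's
- part of the electrophile that has reacted at the end, Wednesday's
- what raising the concentration of free base from its lowest to its highest value here does to the part of the electrophile that has reacted (changes below 5 percentage points count as none) (no change / it rises / it falls)

Up to 1.33 min the beta electrophile falls at 0.492 min⁻¹, at a mean reacted fraction of 0.240. From there to 4.00 min it falls more slowly, at 0.254 min⁻¹, at a mean reacted fraction of 0.608. A straight line through these two points reaches zero at a reacted fraction of 1.00. The beta charge ratio divided by that fraction gives 1.78 of nucleophile used up per electrophile reacted, the nucleophile price. It is a reading and carries the scatter.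

Friday's charges 1.20 of nucleophile per electrophile, below the price. So nucleophile should be the limiting reagent, and 25 min far exceeds the early time constant of the beta run, 2.03 min. This reckoning therefore stops Friday's at 67.6% reacted, and Wednesday's at the same figure by a guess, since no run varied free base.

The forecast is higher: 75% for Friday's, 75% for Wednesday's and no change for the trend, holding that “the endpoint is set by stoichiometry”.

The flask gives 68.6% on Friday's and 69.5% on Wednesday's, so the trend is no change, with a change of 0.86 percentage points.

    nucleophile + acid set free ⇌ protonated nucleophile, settled at all times (K = 1100 M⁻¹)
    acid set free + free base ⇌ salt of the base (K = 1.90 M⁻¹, k = 0.190 M⁻¹ s⁻¹)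
    electrophile + nucleophile → acid set free + target (k = 0.0130 M⁻¹ s⁻¹)
    target ⇌ isomer of the product (K = 0.250, k = 0.00270 s⁻¹)
    target → over-reaction product (k = 0.00390 s⁻¹)

In Friday's flask half of the making of target up to 25 min is done by 0.858 min, whereas free base, by its forward binding of acid set free alone, has a half-life of 100 min at 0.858 min. At 25.0 min Friday's protonated nucleophile stands at 0.401 M against 0.109 M of salt of the base. Friday's has lost 1.73 of unbound nucleophile per electrophile reacted, with 0.98% of the charge still unbound, against the price of 1.78. A neighbour of Friday's with 2.4 M of nucleophile holds 3.00 per electrophile, above the price, and there electrophile runs out first, with 0% of it left and >99.9% reacted.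

All runs were generated by integration from invented constants; the scatter is artificial.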